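**Plan**
Cuts: the two O–CH3 bonds of a dimethyl ether of the target; then C3=C4 and O1–C2 of the pyranone of unit P (the 5-aryloxy-6,7-dihydroxycoumarin; unit Q is its 7-hydroxycoumarin-6-yl group); then C8–C8a of the benzene ring of P; last C5–O, C4a–C4 and C6–C7, which lie on the rim of a squarate.
Enabling feature: in the benzene ring of P the oxygens on C6 and C8a are para and C8a–C4a–C5–C6 are contiguous. This is the signature of a hydroquinone grown from a 4-alkenyl-4-hydroxycyclobutenone, whose vinyl group supplies C7 (with its oxygen) and C8.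
Forward: the four-membered ring receives a 1,3-dithian-2-yl group (masked C4 aldehyde), then unit Q with both of its rings in place as a vinylogous aryl ester (no arylation needed), then a 1-methoxyvinyl group.
Heat converts the four-membered ring into the benzene ring of P; the pyranone of P closes last by Wittig olefination–lactonisation, and BBr3 frees the two remaining phenols.
Stereochemistry: the target has no stereocentre. The only one on the way, the carbinol carbon of the cyclobutenones, is racemic and vanishes on aromatisation.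

Key step: step 5

Assumption: rotation about the diaryl ether is taken as free, so the target is treated as achiral, and all compounds marked starting material are taken as purchasable.

**Step 1**
Reactants: 1 1,3-dithiane; 2 diisopropyl squarate
Product: 5 3-(1,3-dithian-2-yl)-4-isopropoxycyclobut-3-ene-1,2-dione, via 2-lithio-1,3-dithiane 3 (not isolated), via carbinol adduct 4 (not isolated)
Conditions: n-BuLi, THF, −30 °C; add to 2, THF, −78 °C; aq NH4Cl; then conc. HCl (cat.), CH2Cl2, rt
Reagents that add atoms: none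
Why: 1,2-addition of a sulfur-stabilised organolithium to one carbonyl of a dialkyl squarate, followed by acid-catalysed loss of propan-2-ol from the carbinol, is the standard entry to 3-substituted 4-alkoxycyclobutenediones, and the dithiane is inert to the acid.

**Step 2**
Reactants: 5 3-(1,3-dithian-2-yl)-4-isopropoxycyclobut-3-ene-1,2-dione
Product: 6 3-(1,3-dithian-2-yl)-4-hydroxycyclobut-3-ene-1,2-dione
Conditions: 6 M aq HCl, THF, 50 °C
Reagents that add atoms: water, O
Why: Acid hydrolysis of a vinylogous ester (addition–elimination of water at the alkoxy-bearing carbon) is the usual way from semisquaric esters to semisquaric acids, and a 1,3-dithiane does not hydrolyse in aqueous mineral acid without a thiophile.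

**Step 3**
Reactants: 6 3-(1,3-dithian-2-yl)-4-hydroxycyclobut-3-ene-1,2-dione; 7 isoscopoletin (6-hydroxy-7-methoxycoumarin)
Product: 9 3-(1,3-dithian-2-yl)-4-[(7-methoxy-2-oxo-2H-chromen-6-yl)oxy]cyclobut-3-ene-1,2-dione, via semisquaric chloride 8 (not isolated)
Conditions: (COCl)2, DMF (cat.), CH2Cl2, 0 °C to rt, evaporate; then 7, 2,6-lutidine, CH2Cl2–THF, 0 °C to rt
Reagents that add atoms: oxalyl chloride, O=C(Cl)C(=O)Cl (supplies the chlorine of 8; none of its atoms remain in 9)
Why: A semisquaric acid is a vinylogous carboxylic acid, so Vilsmeier-type activation gives the vinylogous acid chloride and addition–elimination by the unhindered phenol gives the vinylogous aryl ester, with 2,6-lutidine chosen because it binds HCl but is too weak to ionise the dithianyl C–H or open the lactone.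

**Step 4**
Reactants: 9 3-(1,3-dithian-2-yl)-4-[(7-methoxy-2-oxo-2H-chromen-6-yl)oxy]cyclobut-3-ene-1,2-dione; 10 methyl vinyl ether
Product: 12 rac-2-(1,3-dithian-2-yl)-4-hydroxy-3-[(7-methoxy-2-oxo-2H-chromen-6-yl)oxy]-4-(1-methoxyethenyl)cyclobut-2-en-1-one, via 1-methoxyvinyllithium 11 (not isolated)
Conditions: 10 (slight excess), t-BuLi, THF, −78 to 0 °C; 11 (1.05 equiv) added slowly to 9, THF, −78 °C; aq NH4Cl at −78 °C
Reagents that add atoms: none
Why: Organolithium 1,2-addition to a 3-alkyl-4-oxy-cyclobutenedione goes to the carbonyl next to the oxygen-bearing carbon, because the other carbonyl is deactivated as a vinylogous ester and is here also shielded by the dithiane, and this strained ketone should outrun the coumarin lactone, ipso attack at C–OAr and proton transfer when one equivalent of the reagent meets 9 at −78 °C; the new carbinol centre forms racemic and is of no consequence.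

**Step 5**
Reactants: 12 rac-2-(1,3-dithian-2-yl)-4-hydroxy-3-[(7-methoxy-2-oxo-2H-chromen-6-yl)oxy]-4-(1-methoxyethenyl)cyclobut-2-en-1-one
Product: 15 6-[2-(1,3-dithian-2-yl)-3,6-dihydroxy-5-methoxyphenoxy]-7-methoxy-2H-chromen-2-one, via dienylketene 13 (not isolated), via cyclohexadienone 14 (not isolated)
Conditions: toluene (degassed, dilute), 110 °C, argon, base-washed glass
Reagents that add atoms: none
Why: At about 110 °C the C1–C4 bond of 12 opens in a conrotatory four-electron process, and since the hydroxyl on C4 is the stronger donor it turns outward, which places the 1-methoxyvinyl group inward, cis to the ketene, in (Z)-dienylketene 13. A disrotatory six-electron electrocyclization then bonds the ketene carbon (C8a of unit P) to the vinyl CH2 (C8) and so closes the six-membered carbocycle as dienone 14, which enolises irreversibly to the aromatic hydroquinone 15. The closest known reaction is the Moore cyclization of 3-alkoxy-4-alkenyl-4-hydroxycyclobutenones to hydroquinones; here an aryloxy group merely sits where the alkoxy spectator usually does. No stereocentre is created and the racemic carbinol carbon of 12 becomes the planar C6. The step needs torquoselectivity, because inward rotation of the hydroxyl would let it add to the ketene and form a lactone, and the donor character of that hydroxyl secures it, while regiochemistry is fixed in advance since ring carbons C1, C2, C3 and C4 of 12 become C8a, C4a, C5 and C6 and the vinyl carbons become C7 and C8. Degassed solvent under argon and base-washed glass protect the oxidisable hydroquinone and the acid-labile enol ether.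

**Step 6**
Reactants: 15 6-[2-(1,3-dithian-2-yl)-3,6-dihydroxy-5-methoxyphenoxy]-7-methoxy-2H-chromen-2-one
Product: 16 3,6-dihydroxy-4-methoxy-2-[(7-methoxy-2-oxo-2H-chromen-6-yl)oxy]benzaldehyde
Conditions: MeI (excess), CaCO3, MeCN–H2O (4:1), 50 °C, argon
Reagents that add atoms: water, O
Why: Alkylative dithiane hydrolysis (S-methylation, ring opening assisted by the electron-rich arene, capture by water) is non-oxidative and so spares the hydroquinone, while insoluble CaCO3 neutralises the acid formed without ionising the phenols.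

**Step 7**
Reactants: 16 3,6-dihydroxy-4-methoxy-2-[(7-methoxy-2-oxo-2H-chromen-6-yl)oxy]benzaldehyde; 17 ethyl (triphenylphosphoranylidene)acetate
Product: 19 6-hydroxy-7-methoxy-5-[(7-methoxy-2-oxo-2H-chromen-6-yl)oxy]-2H-chromen-2-one, via E-cinnamate 18 (not isolated)
Conditions: PhNEt2, reflux (ca. 215 °C), argon
Reagents that add atoms: none
Why: Wittig olefination of a salicylaldehyde with a stabilised ylide in refluxing N,N-diethylaniline is a standard one-flask coumarin synthesis, in which the cinnamate equilibrates thermally to its Z isomer and is drained by lactonisation onto the C8a hydroxyl, the only phenol within reach of the ester.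

**Step 8**
Reactants: 19 6-hydroxy-7-methoxy-5-[(7-methoxy-2-oxo-2H-chromen-6-yl)oxy]-2H-chromen-2-one
Product: 20 6,7-dihydroxy-5-[(7-hydroxy-2-oxo-2H-chromen-6-yl)oxy]-2H-chromen-2-one (CNP0197949.0)
Conditions: BBr3 (excess), CH2Cl2, −78 °C to rt; then H2O
Reagents that add atoms: none
Why: BBr3 cleavage of aryl methyl ethers leaves diaryl ethers and coumarin lactones untouched, as in the routine demethylation of methoxycoumarins to hydroxycoumarins.

**Compound list**
1 | 1,3-dithiane | C1CSCSC1 | starting material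
2 | diisopropyl squarate (3,4-diisopropoxycyclobut-3-ene-1,2-dione) | CC(C)OC1=C(OC(C)C)C(=O)C1=O | starting material
3 | 2-lithio-1,3-dithiane | [Li]C1SCCCS1 | intermediate
4 | rac-4-(1,3-dithian-2-yl)-4-hydroxy-2,3-diisopropoxycyclobut-2-en-1-one | CC(C)OC1=C(OC(C)C)C(O)(C2SCCCS2)C1=O | intermediate
5 | 3-(1,3-dithian-2-yl)-4-isopropoxycyclobut-3-ene-1,2-dione | CC(C)OC1=C(C2SCCCS2)C(=O)C1=O | intermediate
6 | 3-(1,3-dithian-2-yl)-4-hydroxycyclobut-3-ene-1,2-dione | OC1=C(C2SCCCS2)C(=O)C1=O | intermediate
7 | isoscopoletin (6-hydroxy-7-methoxy-2H-chromen-2-one) | COc1cc2oc(=O)ccc2cc1O | starting material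
8 | 3-chloro-4-(1,3-dithian-2-yl)cyclobut-3-ene-1,2-dione | ClC1=C(C2SCCCS2)C(=O)C1=O | intermediate
9 | 3-(1,3-dithian-2-yl)-4-[(7-methoxy-2-oxo-2H-chromen-6-yl)oxy]cyclobut-3-ene-1,2-dione | O=C1C(=O)C(C2SCCCS2)=C1Oc1cc2ccc(=O)oc2cc1OC | intermediate
10 | methyl vinyl ether | COC=C | starting material
11 | 1-methoxyvinyllithium | [Li]C(=C)OC | intermediate
12 | rac-2-(1,3-dithian-2-yl)-4-hydroxy-3-[(7-methoxy-2-oxo-2H-chromen-6-yl)oxy]-4-(1-methoxyethenyl)cyclobut-2-en-1-one | O=C1C(C2SCCCS2)=C(Oc2cc3ccc(=O)oc3cc2OC)C1(O)C(OC)=C | intermediate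
13 | (3Z)-2-(1,3-dithian-2-yl)-4-hydroxy-5-methoxy-3-[(7-methoxy-2-oxo-2H-chromen-6-yl)oxy]hexa-1,3,5-trien-1-one | O=C=C(C1SCCCS1)/C(Oc1cc2ccc(=O)oc2cc1OC)=C(/O)C(=C)OC | intermediate
14 | 2-(1,3-dithian-2-yl)-4-hydroxy-5-methoxy-3-[(7-methoxy-2-oxo-2H-chromen-6-yl)oxy]cyclohexa-2,4-dien-1-one | O=C1CC(OC)=C(O)C(Oc2cc3ccc(=O)oc3cc2OC)=C1C1SCCCS1 | intermediate
15 | 6-[2-(1,3-dithian-2-yl)-3,6-dihydroxy-5-methoxyphenoxy]-7-methoxy-2H-chromen-2-one | COc1cc(O)c(C2SCCCS2)c(Oc2cc3ccc(=O)oc3cc2OC)c1O | intermediate
16 | 3,6-dihydroxy-4-methoxy-2-[(7-methoxy-2-oxo-2H-chromen-6-yl)oxy]benzaldehyde | COc1cc(O)c(C=O)c(Oc2cc3ccc(=O)oc3cc2OC)c1O | intermediate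
17 | ethyl (triphenylphosphoranylidene)acetate | CCOC(=O)C=P(c1ccccc1)(c1ccccc1)c1ccccc1 | starting material
18 | ethyl (E)-3-{3,6-dihydroxy-4-methoxy-2-[(7-methoxy-2-oxo-2H-chromen-6-yl)oxy]phenyl}prop-2-enoate | CCOC(=O)/C=C/c1c(O)cc(OC)c(O)c1Oc1cc2ccc(=O)oc2cc1OC | intermediate
19 | 6-hydroxy-7-methoxy-5-[(7-methoxy-2-oxo-2H-chromen-6-yl)oxy]-2H-chromen-2-one | COc1cc2oc(=O)ccc2c(Oc2cc3ccc(=O)oc3cc2OC)c1O | intermediate
20 | 6,7-dihydroxy-5-[(7-hydroxy-2-oxo-2H-chromen-6-yl)oxy]-2H-chromen-2-one (CNP0197949.0) | O=c1ccc2cc(Oc3c(O)c(O)cc4oc(=O)ccc34)c(O)cc2o1 | target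

Total step count: 8. Longest linear sequence: 8 steps (from 1 and 2 to 20).

**Steps most likely to fail**

Step 4. The carbanion may be used up by proton transfer from the dithianyl C–H, which is acidified by two sulfur atoms and by vinylogy with the ring carbonyl. To a lesser degree it may be lost by attack on the lactone of unit Q or by ipso displacement of the aryloxide.

The fallback changes the aldehyde mask from S,S to O,O before the carbanion stage. The carbon acid is then comparable to that of the simple 3-alkyl semisquarates, for which this addition is routine.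
- Setting out from 5, PhI(OCOCF3)2 in MeOH should exchange the dithiane for the acetal and give 3-(dimethoxymethyl)-4-isopropoxycyclobut-3-ene-1,2-dione F1.
- The vinylogous ester is then cleaved with one equivalent of NaOH in THF–H2O at 0 °C (acid would strip the acetal) to sodium 2-(dimethoxymethyl)-3,4-dioxocyclobut-1-en-1-olate F2.
- The dried salt reacts with (COCl)2 and catalytic DMF to give 3-chloro-4-(dimethoxymethyl)cyclobut-3-ene-1,2-dione F3.
- With 7 and 2,6-lutidine this gives 3-(dimethoxymethyl)-4-[(7-methoxy-2-oxo-2H-chromen-6-yl)oxy]cyclobut-3-ene-1,2-dione F4.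
- Addition of 11 at −78 °C should give rac-2-(dimethoxymethyl)-4-hydroxy-3-[(7-methoxy-2-oxo-2H-chromen-6-yl)oxy]-4-(1-methoxyethenyl)cyclobut-2-en-1-one F5.
- Thermolysis in toluene gives 6-[2-(dimethoxymethyl)-3,6-dihydroxy-5-methoxyphenoxy]-7-methoxy-2H-chromen-2-one F6.
- Pyridinium p-toluenesulfonate in wet acetone releases the aldehyde, so the route is rejoined at 16 and step 6 falls away.

Step 5. Ring opening with the hydroxyl turning inward, followed by its addition to the ketene, would divert material to a lactone. The free carbinol or traces of acid may also cost the enol ether before the ring opens.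

The fallback caps the carbinol, so that no hydroxyl can reach the ketene and a bulkier donor reinforces outward rotation.
- From 12, Et3SiOTf and 2,6-lutidine in CH2Cl2 at −78 °C give the triethylsilyl ether of carbinol 12 F7.
- Heating in toluene gives the C6-O-triethylsilyl hydroquinone F8, which is also less prone to air oxidation.
- Et3N·3HF in THF removes silicon and returns the route to 15.

Step 6. S-Methylation may be slow at a dithiane flanked by two ortho substituents. During long heating the hydroquinone may be lost through air oxidation or O-methylation.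

The fallback takes the hydroquinone out of play first, which allows a fast oxidative cleavage.
- From 15, Ac2O–pyridine gives 2-(1,3-dithian-2-yl)-5-methoxy-3-[(7-methoxy-2-oxo-2H-chromen-6-yl)oxy]benzene-1,4-diyl diacetate F9.
- PhI(OCOCF3)2 in MeCN–H2O at 0 °C cleaves the dithiane to 2-formyl-5-methoxy-3-[(7-methoxy-2-oxo-2H-chromen-6-yl)oxy]benzene-1,4-diyl diacetate F10.
- K2CO3 in MeOH at 0 °C under argon, followed by acidification (which recloses any opened lactone), gives 16.

**Further compounds**
F1 | step 4 | 3-(dimethoxymethyl)-4-isopropoxycyclobut-3-ene-1,2-dione | CC(C)OC1=C(C(OC)OC)C(=O)C1=O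
F2 | step 4 | sodium 2-(dimethoxymethyl)-3,4-dioxocyclobut-1-en-1-olate | [Na+].[O-]C1=C(C(OC)OC)C(=O)C1=O
F3 | step 4 | 3-chloro-4-(dimethoxymethyl)cyclobut-3-ene-1,2-dione | ClC1=C(C(OC)OC)C(=O)C1=O
F4 | step 4 | 3-(dimethoxymethyl)-4-[(7-methoxy-2-oxo-2H-chromen-6-yl)oxy]cyclobut-3-ene-1,2-dione | O=C1C(=O)C(C(OC)OC)=C1Oc1cc2ccc(=O)oc2cc1OC
F5 | step 4 | rac-2-(dimethoxymethyl)-4-hydroxy-3-[(7-methoxy-2-oxo-2H-chromen-6-yl)oxy]-4-(1-methoxyethenyl)cyclobut-2-en-1-one | O=C1C(C(OC)OC)=C(Oc2cc3ccc(=O)oc3cc2OC)C1(O)C(OC)=C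
F6 | step 4 | 6-[2-(dimethoxymethyl)-3,6-dihydroxy-5-methoxyphenoxy]-7-methoxy-2H-chromen-2-one | COc1cc(O)c(C(OC)OC)c(Oc2cc3ccc(=O)oc3cc2OC)c1O
F7 | step 5 | triethylsilyl ether of carbinol 12: rac-2-(1,3-dithian-2-yl)-3-[(7-methoxy-2-oxo-2H-chromen-6-yl)oxy]-4-(1-methoxyethenyl)-4-[(triethylsilyl)oxy]cyclobut-2-en-1-one | O=C1C(C2SCCCS2)=C(Oc2cc3ccc(=O)oc3cc2OC)C1(O[Si](CC)(CC)CC)C(OC)=C
F8 | step 5 | C6-O-triethylsilyl hydroquinone: 6-{2-(1,3-dithian-2-yl)-3-hydroxy-5-methoxy-6-[(triethylsilyl)oxy]phenoxy}-7-methoxy-2H-chromen-2-one | COc1cc(O)c(C2SCCCS2)c(Oc2cc3ccc(=O)oc3cc2OC)c1O[Si](CC)(CC)CC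
F9 | step 6 | 2-(1,3-dithian-2-yl)-5-methoxy-3-[(7-methoxy-2-oxo-2H-chromen-6-yl)oxy]benzene-1,4-diyl diacetate | COc1cc(OC(C)=O)c(C2SCCCS2)c(Oc2cc3ccc(=O)oc3cc2OC)c1OC(C)=O
F10 | step 6 | 2-formyl-5-methoxy-3-[(7-methoxy-2-oxo-2H-chromen-6-yl)oxy]benzene-1,4-diyl diacetate | COc1cc(OC(C)=O)c(C=O)c(Oc2cc3ccc(=O)oc3cc2OC)c1OC(C)=O
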